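**Retrosynthetic overview**
- The target comes from its 2'-O-silyl ether, which is cleaved in the same flask as the key step.
- Rings C and A form in one operation from an acyclic (S)-β-hydroxy ynone carrying a 4-alkynyl-2,3,4-trimethoxycyclobutenone: 6-endo-dig O-cyclisation closes ring C (O1–C8a), then 4π-opening/6π-closure of the resulting 4-alkenylcyclobutenone builds ring A (C4a–C5). The squarate carbons become C5–C8.
- The β-hydroxy ynone comes from a catalytic enantioselective Mukaiyama aldol (C2–C3 bond, sets C2) between a 2-silyloxy-enyne and O-silylated 2-hydroxy-6-methoxybenzaldehyde.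
- The enyne-cyclobutenone comes from dimethyl squarate and the lithiated silyl enol ether of 3-butyn-2-one, quenched with MeOTf (this methyl becomes 8-OMe).
- Ring B is bought intact; ring A is made de novo, so no penta-oxygenated arene is needed.

Assumption: the squarate-derived quaternary carbon in 5, 6 and 9–11 is carried as a racemate (it becomes sp2 in step 5), so its SMILES centre is left undefined and 9–11 are epimer mixtures at that carbon only; 1, 3 and 7 are taken as catalogue chemicals.

**Step 1**
Reactants: 1 3-butyn-2-one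
Product: 2 tert-butyl(but-1-en-3-yn-2-yloxy)dimethylsilane
Conditions: TBSOTf, i-Pr2NEt, CH2Cl2, −78 → 0 °C
Reagents that add atoms: tert-butyldimethylsilyl triflate, CC(C)(C)[Si](C)(C)OS(=O)(=O)C(F)(F)F
Why: Soft enolisation/O-silylation (silyl enol ether formation) of a methyl ketone that can enolise only toward CH3; the hindered amine avoids aza-Michael addition to the ynone.

**Step 2**
Reactants: 2 tert-butyl(but-1-en-3-yn-2-yloxy)dimethylsilane; 3 dimethyl squarate (3,4-dimethoxycyclobut-3-ene-1,2-dione)
Product: 6 rac-4-{3-[(tert-butyldimethylsilyl)oxy]but-3-en-1-yn-1-yl}-2,3,4-trimethoxycyclobut-2-en-1-one, via lithium acetylide 4 (not isolated), via lithium alkoxide 5 (not isolated)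
Conditions: n-BuLi, THF, −78 °C; cannulate into 3, THF, −78 °C; then MeOTf, −78 → 0 °C
Reagents that add atoms: methyl triflate, COS(=O)(=O)C(F)(F)F
Why: Alkyne deprotonation and 1,2-addition of the lithium acetylide to one squarate carbonyl (the standard entry to Moore ring-expansion substrates), then O-methylation of the tertiary alkoxide; the enol silane is inert to the acetylide at −78 °C.

**Step 3**
Reactants: 7 2-hydroxy-6-methoxybenzaldehyde
Product: 8 2-[(tert-butyldimethylsilyl)oxy]-6-methoxybenzaldehyde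
Conditions: TBSCl, imidazole, DMF, 23 °C
Reagents that add atoms: tert-butyldimethylsilyl chloride, CC(C)(C)[Si](C)(C)Cl
Why: Standard phenol O-silylation (Corey conditions); the free phenol would otherwise quench SiCl4 in step 4 and make the benzylic carbinol of 10 an o-quinone-methide precursor.

**Step 4**
Reactants: 6 rac-4-{3-[(tert-butyldimethylsilyl)oxy]but-3-en-1-yn-1-yl}-2,3,4-trimethoxycyclobut-2-en-1-one; 8 2-[(tert-butyldimethylsilyl)oxy]-6-methoxybenzaldehyde
Product: 10 4-{(5S)-5-[2-(tert-butyldimethylsilyloxy)-6-methoxyphenyl]-5-hydroxy-3-oxopent-1-yn-1-yl}-2,3,4-trimethoxycyclobut-2-en-1-one, via trichlorosilyl aldolate 9 (not isolated)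
Conditions: SiCl4 (1.5 equiv), (S,S)-Denmark binaphthyldiamine bisphosphoramide (5 mol %), i-Pr2NEt (10 mol %), CH2Cl2, −78 °C; sat. aq NaHCO3
Reagents that add atoms: none
Why: Denmark's Lewis-base-catalysed, SiCl4-mediated Mukaiyama aldol, in which the chiral phosphoramide-bound trichlorosilyl cation activates the aldehyde and the enol silane must add to its Si face through an open transition state to set the (S)-carbinol that becomes C2; the catalyst hand is my expectation, not a checked assignment, so the product configuration is verified by Mosher analysis and the antipodal catalyst used if it is reversed.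

**Step 5**
Reactants: 10 4-{(5S)-5-[2-(tert-butyldimethylsilyloxy)-6-methoxyphenyl]-5-hydroxy-3-oxopent-1-yn-1-yl}-2,3,4-trimethoxycyclobut-2-en-1-one
Product: 15 (2S)-5-hydroxy-2-(2-hydroxy-6-methoxyphenyl)-6,7,8-trimethoxychroman-4-one, via pyranone-cyclobutenone 11 (not isolated), via dienylketene 12 (not isolated), via cyclohexadienone 13 (not isolated), via silyl-protected flavanone 14 (not isolated)
Conditions: (Ph3P)AuNTf2 (2 mol %), PhMe, 23 °C; then PPh3 (5 mol %), 120 °C (sealed); then KHF2, MeOH, 23 °C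
Reagents that add atoms: none
Why: Proposed new method: gold activates the ynone so the secondary hydroxyl adds 6-endo-dig at the β-carbon (ring C, with the preset C2 centre a spectator), which converts the alkynylcyclobutenone into a 4-alkenyl-4-methoxycyclobutenone that on heating undergoes conrotatory 4π opening (methoxy outward, alkenyl inward), 6π electrocyclisation of the dienylketene onto the nucleophilic enone α-carbon and enolisation to the 5-hydroxy-6,7,8-trimethoxy arene (ring A), after which mildly acidic bifluoride removes the aryl silyl ether without forming a phenoxide that could open the ring; the closest known reactions are the gold-catalysed cyclisation of β-hydroxy ynones to 2,3-dihydro-4H-pyran-4-ones and the Moore ring expansion of 4-alkenyl-4-alkoxycyclobutenones derived from squarates and α-lithiated cyclic enol ethers.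

**Compound list**
1 | 3-butyn-2-one | CC(=O)C#C | starting material
2 | tert-butyl(but-1-en-3-yn-2-yloxy)dimethylsilane | C=C(O[Si](C)(C)C(C)(C)C)C#C | intermediate
3 | dimethyl squarate | COC1=C(OC)C(=O)C1=O | starting material
4 | lithium acetylide of 2 (not isolated) | [Li]C#CC(=C)O[Si](C)(C)C(C)(C)C | intermediate
5 | lithium alkoxide adduct of 4 and 3 (not isolated) | COC1=C(OC)C(O[Li])(C#CC(=C)O[Si](C)(C)C(C)(C)C)C1=O | intermediate
6 | rac-4-{3-[(tert-butyldimethylsilyl)oxy]but-3-en-1-yn-1-yl}-2,3,4-trimethoxycyclobut-2-en-1-one | COC1=C(OC)C(OC)(C#CC(=C)O[Si](C)(C)C(C)(C)C)C1=O | intermediate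
7 | 2-hydroxy-6-methoxybenzaldehyde | COc1cccc(O)c1C=O | starting material
8 | 2-[(tert-butyldimethylsilyl)oxy]-6-methoxybenzaldehyde | COc1cccc(O[Si](C)(C)C(C)(C)C)c1C=O | intermediate
9 | (S)-O-trichlorosilyl aldolate (not isolated) | COc1cccc(O[Si](C)(C)C(C)(C)C)c1[C@@H](O[Si](Cl)(Cl)Cl)CC(=O)C#CC1(OC)C(OC)=C(OC)C1=O | intermediate
10 | 4-{(5S)-5-[2-(tert-butyldimethylsilyloxy)-6-methoxyphenyl]-5-hydroxy-3-oxopent-1-yn-1-yl}-2,3,4-trimethoxycyclobut-2-en-1-one | COc1cccc(O[Si](C)(C)C(C)(C)C)c1[C@@H](O)CC(=O)C#CC1(OC)C(OC)=C(OC)C1=O | intermediate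
11 | (2S)-2-[2-(tert-butyldimethylsilyloxy)-6-methoxyphenyl]-6-(1,2,3-trimethoxy-4-oxocyclobut-2-en-1-yl)-2,3-dihydro-4H-pyran-4-one (not isolated) | COc1cccc(O[Si](C)(C)C(C)(C)C)c1[C@@H]1CC(=O)C=C(O1)C1(OC)C(OC)=C(OC)C1=O | intermediate
12 | (Z)-dienylketene from ring opening of 11 (not isolated) | COc1cccc(O[Si](C)(C)C(C)(C)C)c1[C@@H]1CC(=O)C=C(O1)/C(OC)=C(OC)\C(OC)=C=O | intermediate
13 | (2S)-2-[2-(tert-butyldimethylsilyloxy)-6-methoxyphenyl]-6,7,8-trimethoxy-2,3-dihydro-4H-chromene-4,5(4aH)-dione (not isolated) | COc1cccc(O[Si](C)(C)C(C)(C)C)c1[C@@H]1CC(=O)C2C(=O)C(OC)=C(OC)C(OC)=C2O1 | intermediate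
14 | (2S)-2-[2-(tert-butyldimethylsilyloxy)-6-methoxyphenyl]-5-hydroxy-6,7,8-trimethoxychroman-4-one (not isolated) | COc1cccc(O[Si](C)(C)C(C)(C)C)c1[C@@H]1CC(=O)c2c(O)c(OC)c(OC)c(OC)c2O1 | intermediate
15 | (2S)-5-hydroxy-2-(2-hydroxy-6-methoxyphenyl)-6,7,8-trimethoxychroman-4-one | COc1cccc(O)c1[C@@H]1CC(=O)c2c(O)c(OC)c(OC)c(OC)c2O1 | target

**Totals**
Total steps: 5. Longest linear sequence: 4 (steps 1, 2, 4, 5 from 3-butyn-2-one); step 3 is a one-step side branch.

**Steps most likely to fail, with fallbacks**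

Step 5 (two-ring cascade). The gold-triggered 6-endo closure next to the quaternary carbon may stall, or the catalyst may not tolerate the cyclobutenone. The fallback sets out from 10. Diethylamine (1.2 equiv, EtOH, 0 → 23 °C) adds across the ynone to give the β-aminoenone 4-{(1E,5S)-5-[2-(tert-butyldimethylsilyloxy)-6-methoxyphenyl]-1-(diethylamino)-5-hydroxy-3-oxopent-1-en-1-yl}-2,3,4-trimethoxycyclobut-2-en-1-one F1, which is isolated. PPTS (1 equiv, PhMe, 23–40 °C) then closes ring C by intramolecular O-for-N addition–elimination with loss of diethylamine. This forms 11 in the flask, and the heating and bifluoride stages of step 5 follow unchanged, so both rings still form in one operation. The route is rejoined at 11.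

Step 4 (enantioselective aldol). Selectivity may be poor with the hindered 2,6-dioxygenated aldehyde. The fallback sets out from 6 and 8. An achiral Mukaiyama aldol (BF3·OEt2, CH2Cl2, −78 °C) gives rac-4-{5-[2-(tert-butyldimethylsilyloxy)-6-methoxyphenyl]-5-hydroxy-3-oxopent-1-yn-1-yl}-2,3,4-trimethoxycyclobut-2-en-1-one F2. Stereocontrol is then moved to an acylative kinetic resolution of the benzylic alcohol with Birman's (R)-benzotetramisole (4 mol %), isobutyric anhydride (0.6 equiv), i-Pr2NEt, CHCl3, 0 °C. The fast-reacting enantiomer becomes (1R)-1-[2-(tert-butyldimethylsilyloxy)-6-methoxyphenyl]-3-oxo-5-(1,2,3-trimethoxy-4-oxocyclobut-2-en-1-yl)pent-4-yn-1-yl 2-methylpropanoate F3, and the unreacted (S)-alcohol is recovered by chromatography (at most 50 %). The catalyst hand follows the benzylic-alcohol model; the antipode is used if the fast-reacting enantiomer proves to be S. The route is rejoined at 10.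

Step 2 (acetylide addition and methylation). Lithiated 2 or its enol silane may not survive the addition and triflate quench. The fallback sets out from 3 and builds the enol silane last. Monolithium acetylide (acetylene, n-BuLi, THF, −78 °C) then MeOTf gives rac-4-ethynyl-2,3,4-trimethoxycyclobut-2-en-1-one F4. Acyl Sonogashira coupling with acetyl chloride (PdCl2(PPh3)2, CuI, Et3N, THF, 23 °C) gives the methyl ynone rac-2,3,4-trimethoxy-4-(3-oxobut-1-yn-1-yl)cyclobut-2-en-1-one F5. TBSOTf/i-Pr2NEt (CH2Cl2, −78 °C) then silylates the methyl ketone. The route is rejoined at 6.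

**Further compounds**
F1 | step 5 | 4-{(1E,5S)-5-[2-(tert-butyldimethylsilyloxy)-6-methoxyphenyl]-1-(diethylamino)-5-hydroxy-3-oxopent-1-en-1-yl}-2,3,4-trimethoxycyclobut-2-en-1-one | COc1cccc(O[Si](C)(C)C(C)(C)C)c1[C@@H](O)CC(=O)/C=C(/N(CC)CC)C1(OC)C(OC)=C(OC)C1=O
F2 | step 4 | rac-4-{5-[2-(tert-butyldimethylsilyloxy)-6-methoxyphenyl]-5-hydroxy-3-oxopent-1-yn-1-yl}-2,3,4-trimethoxycyclobut-2-en-1-one | COc1cccc(O[Si](C)(C)C(C)(C)C)c1C(O)CC(=O)C#CC1(OC)C(OC)=C(OC)C1=O
F3 | step 4 | (1R)-1-[2-(tert-butyldimethylsilyloxy)-6-methoxyphenyl]-3-oxo-5-(1,2,3-trimethoxy-4-oxocyclobut-2-en-1-yl)pent-4-yn-1-yl 2-methylpropanoate | COc1cccc(O[Si](C)(C)C(C)(C)C)c1[C@H](OC(=O)C(C)C)CC(=O)C#CC1(OC)C(OC)=C(OC)C1=O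
F4 | step 2 | rac-4-ethynyl-2,3,4-trimethoxycyclobut-2-en-1-one | COC1=C(OC)C(OC)(C#C)C1=O
F5 | step 2 | rac-2,3,4-trimethoxy-4-(3-oxobut-1-yn-1-yl)cyclobut-2-en-1-one | COC1=C(OC)C(OC)(C#CC(C)=O)C1=O
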